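3 questions stand for this flask, and I kept one ledger for them, on the solid substrate, the limiting reagent.

- midnight: solid substrate 30 mM; run made earlier
- flask: solid substrate 20 mM; time 30 h

- midnight (time / h: target / %, isomer of the product A / %): 0.250: 2, 2; 0.417: 1, 11; 0.833: 1, 17; 1.50: 4, 39; 3.00: 6, 82

(standard deviation of a reading: 2 percentage points)

- given per volume of solution although it is solid: solid substrate
- at the start none of the solid substrate is in solution
- what has only dissolved of solid substrate counts as not reacted
- the reaction counts as stopped when no species that holds the solid substrate changes by six tenths of a point or more over the second half of the time

- which holds at 30 h: what has brought the reaction to rest, or that it has not come to rest (for what has run out or reacted, a solid counts together with what of it has only dissolved) (forward and back rates have come level / it is still moving / all of the solid substrate has reacted)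
- how much target there is at 30 h, in percent of the solid substrate charged
- how much isomer of the product A there is at 30 h, in percent of the solid substrate charged

In the midnight run, target and isomer of the product A together read 88.0% of the charge at 3.00 h, and their sum had climbed roughly in a line. Assuming the pace holds while solid lasts, I took it from that last point:

pace = 88.0% × 30 mM / 3.00 h = 8.80 mM/h

drain time of the flask = 20 mM / 8.80 mM/h = 2.27 h

This drain time, the charge of solid substrate over the pace of read product, is shorter than the 30 h allowed, so I closed the solid entry of the flask's ledger early.

One entry stayed open:

unread at the last midnight reading = 12.0%

The readings, each scattering by 2 percentage points, could not say whether that share was solid still to come or material held somewhere unread. I therefore committed the flask's target plus isomer of the product A to a range from 88.0% to 100%.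

The forecast, at the top of that range, gave this end: all of the solid substrate has reacted, with 7% target and 93% isomer of the product A, and noted: "The runs show no sign of levelling off".

The flask gave this end: forward and back rates have come level, with 3.03% target and 84.9% isomer of the product A at 30 h.

    starting material ⇌ target (K = 0.850, k = 0.0610 /min)
    target ⇌ isomer of the product A (K = 28.0, k = 0.830 /min)
    isomer of the product A ⇌ isomer of the product B (K = 0.100, k = 1.50 /min)
    solid substrate ⇌ starting material, rate k4*(cs4 - [starting material]) while solid is left; crystals form when [starting material] > cs4 (solubility = 9.00 mM, k = 0.0310 /min)

Against the drain time of 2.27 h, solid substrate in the flask stood at 0% by 3.00 h, and the open entry closed on 3.57% starting material and 8.49% isomer of the product B. In the flask, target's forward half-life towards isomer of the product A was 0.84 min at 30.0 h, far shorter than that time, with backward turnover 98% of the forward one. The neighbour charged with 5.0 mM had a drain time of 0.568 h, and at 30.0 h it held 3.03% target and 84.9% isomer of the product A.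

The data come from a simulation for substances that don't exist; scatter was added.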